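**Plan**

1. Retrosynthesis: the C2=C3 alkene and the C16–O bond go first, then ring D at C13–C16 and C15–C16, ring C at C8–C14 and C9–C11, the lactone at C8=C9 and at the O–C7 acyl bond, and last the C10–C9, C10–C20 and C5–C6 bonds of ring A.
2. Forward: ring A is dressed first (C6, then C20 and C9 on C10), the spiro lactone is closed by Knoevenagel condensation, ring C is annulated with butadiene, ring D is closed by a vinyl-radical cyclisation, and the C16 carbinol and the ring A enone come last.
3. Enabling feature: C8 carries both the C7 lactone carbonyl and the C15 ketone carbon and is bonded to C9. A C8=C9 double bond inside the lactone ring (C10, C20, O, C7, C8, C9) is therefore a doubly activated dienophile, and both of its carbons are members of ring C (C8, C9, C11, C12, C13, C14).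
4. Stereochemistry: C5 from a rhodium/BINAP conjugate addition; C10 from entry of the C9 electrophile anti to the C5 branch; C8 and C9 together from suprafacial addition of butadiene to the C1 face of the spiro lactone; C13 from the geometry of the bridging radical closure; C16 from exo-face capture of oxygen.

Key step: step 12

Remark: all intermediates carry the ent-kaurane atom numbers of the target (ring A = C1–C5 and C10, C6 on C5, C20 and C9 on C10), and the BINAP antipode in step 2 is assigned by analogy with the known sense of induction on cyclohex-2-enone.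

**Route**

Step 1
Reactants: 1 4,4-dimethylcyclohex-2-en-1-one
Product: 2 4,4-dimethylcyclohexa-2,5-dien-1-one
Conditions: DDQ (1.3 equiv), TsOH·H2O (cat.), 1,4-dioxane, reflux
Reagents that add atoms: none
Why: Quinone dehydrogenation of a 4,4-disubstituted cyclohexenone (dienolisation toward C10, hydride transfer from C5 to DDQ) is the classical entry to cross-conjugated cyclohexadienones, and the quaternary C4 excludes aromatisation.

Step 2
Reactants: 2 4,4-dimethylcyclohexa-2,5-dien-1-one; 3 (E)-(2-phenylethenyl)boronic acid
Product: 4 (5R)-4,4-dimethyl-5-[(E)-2-phenylethenyl]cyclohex-2-en-1-one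
Conditions: [Rh(OH)((R)-BINAP)]2 (2.5 mol %), 3 (1.2 equiv), 1,4-dioxane/H2O (10:1), 35 °C
Reagents that add atoms: none
Why: Hayashi–Miyaura asymmetric 1,4-addition: the alkenyl–rhodium species inserts one of the two homotopic enone units and water protonates the rhodium enolate, so C5 is set by the ligand (the R antipode is expected to give the 5R adduct), while the second enone unit survives and blocks C2 during steps 5 and 7.

Step 3
Reactants: 4 (5R)-4,4-dimethyl-5-[(E)-2-phenylethenyl]cyclohex-2-en-1-one
Product: 6 (5S)-5-(hydroxymethyl)-4,4-dimethylcyclohex-2-en-1-one, via aldehyde 5 (not isolated)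
Conditions: OsO4 (2 mol %), NaIO4 (4 equiv), 2,6-lutidine, 1,4-dioxane/H2O (3:1), rt; extraction; then NaBH4, MeOH/CH2Cl2, −78 °C
Reagents that add atoms: osmium tetroxide, O=[Os](=O)(=O)=O (oxygen carrier, reoxidised by sodium periodate, [Na+].[O-]I(=O)(=O)=O)
Why: Lemieux–Johnson cleavage takes the electron-richer styrene-type alkene in preference to the electron-poor enone alkene, and borohydride at low temperature reduces the aldehyde but not the conjugated ketone; C5 keeps its configuration provided the alpha-branched aldehyde is reduced without delay.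

Step 4
Reactants: 6 (5S)-5-(hydroxymethyl)-4,4-dimethylcyclohex-2-en-1-one
Product: 7 (5S)-5-[(tert-butyldimethylsilyloxy)methyl]-4,4-dimethylcyclohex-2-en-1-one
Conditions: TBSCl, imidazole, DMF, 0 °C → rt
Reagents that add atoms: tert-butyldimethylsilyl chloride, CC(C)(C)[Si](C)(C)Cl
Why: Standard silylation of a primary alcohol; the ether keeps the hydroxyl from adding to C3 of the enone and marks O6 as the oxygen that stays protected to the end.

Step 5
Reactants: 7 (5S)-5-[(tert-butyldimethylsilyloxy)methyl]-4,4-dimethylcyclohex-2-en-1-one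
Product: 8 (5S,6R)-5-[(tert-butyldimethylsilyloxy)methyl]-6-(hydroxymethyl)-4,4-dimethylcyclohex-2-en-1-one
Conditions: LiN(iPr)2 (1.1 equiv), THF, −78 °C; monomeric formaldehyde in THF (from cracked paraformaldehyde), −78 °C; AcOH quench at −78 °C
Reagents that add atoms: formaldehyde, C=O
Why: Kinetic alpha-prime deprotonation of the cross-conjugated enone can only occur at C10 (C2 is sp2, C4 is quaternary), and the lithium dienolate undergoes aldol addition to formaldehyde; the new C10 centre (expected trans to the C5 branch) is of no consequence because C10 becomes planar again in step 7.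

Step 6
Reactants: 8 (5S,6R)-5-[(tert-butyldimethylsilyloxy)methyl]-6-(hydroxymethyl)-4,4-dimethylcyclohex-2-en-1-one
Product: 9 (5S,6R)-6-[(benzyloxy)methyl]-5-[(tert-butyldimethylsilyloxy)methyl]-4,4-dimethylcyclohex-2-en-1-one
Conditions: benzyl 2,2,2-trichloroacetimidate, TfOH (5 mol %), CH2Cl2/cyclohexane, 0 °C
Reagents that add atoms: benzyl 2,2,2-trichloroacetimidate, ClC(Cl)(Cl)C(=N)OCc1ccccc1
Why: Acid-catalysed O-benzylation with the trichloroacetimidate avoids the basic conditions under which a beta-hydroxy ketone would undergo retro-aldol cleavage or dehydration.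

Step 7
Reactants: 9 (5S,6R)-6-[(benzyloxy)methyl]-5-[(tert-butyldimethylsilyloxy)methyl]-4,4-dimethylcyclohex-2-en-1-one
Product: 11 (5R,6S)-6-[(benzyloxy)methyl]-5-[(tert-butyldimethylsilyloxy)methyl]-6-(dimethoxymethyl)-4,4-dimethylcyclohex-2-en-1-one, via silyl dienol ether 10 (not isolated)
Conditions: LiN(iPr)2/Me3SiCl (premixed), THF, −78 °C; pentane, filtration, concentration; then HC(OMe)3, Me3SiOTf (20 mol %), CH2Cl2, −78 °C; NaHCO3
Reagents that add atoms: trimethyl orthoformate, COC(OC)OC; chlorotrimethylsilane, C[Si](C)(C)Cl (silicon retained only in 10)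
Why: In-situ silyl trapping of the C10 lithium enolate should outrun beta-elimination of benzyl oxide, and the 2-silyloxy diene then adds in a Mukaiyama-type reaction to the dimethoxycarbenium ion from the orthoformate; the electrophile is expected to enter C10 on the face opposite the adjacent CH2OTBS group at C5, which places C9 trans and C20 cis to C6 as in the target.

Step 8
Reactants: 11 (5R,6S)-6-[(benzyloxy)methyl]-5-[(tert-butyldimethylsilyloxy)methyl]-6-(dimethoxymethyl)-4,4-dimethylcyclohex-2-en-1-one
Product: 12 (2S,3R)-3-[(tert-butyldimethylsilyloxy)methyl]-2-(dimethoxymethyl)-2-(hydroxymethyl)-4,4-dimethylcyclohexan-1-one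
Conditions: H2 (1 atm), Pd/C (10 wt %), EtOAc, rt
Reagents that add atoms: none
Why: Heterogeneous catalytic hydrogenation saturates the C2=C3 enone alkene, whose blocking role is over, and hydrogenolyses the benzyl ether in the same operation, freeing the C20 hydroxyl while acetal, ketone and silyl ether stay intact.

Step 9
Reactants: 13 Meldrum's acid
Product: 14 3-(ethylsulfanyl)-3-oxopropanoic acid
Conditions: EtSH (excess), toluene, sealed tube, 90 °C
Reagents that add atoms: ethanethiol, CCS
Why: Thermal ring opening of Meldrum's acid by a thiol with loss of acetone is the standard preparation of malonic acid half thioesters.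

Step 10
Reactants: 12 (2S,3R)-3-[(tert-butyldimethylsilyloxy)methyl]-2-(dimethoxymethyl)-2-(hydroxymethyl)-4,4-dimethylcyclohexan-1-one; 14 3-(ethylsulfanyl)-3-oxopropanoic acid
Product: 15 [(1S,6R)-6-[(tert-butyldimethylsilyloxy)methyl]-1-(dimethoxymethyl)-5,5-dimethyl-2-oxocyclohexyl]methyl 3-(ethylsulfanyl)-3-oxopropanoate
Conditions: 14 (1.5 equiv), N,N'-dicyclohexylcarbodiimide, CH2Cl2, 0 °C → rt
Reagents that add atoms: none
Why: Carbodiimide esterification of a malonic half acid (which runs through an acylketene) acylates the neopentyl C20 hydroxyl under neutral conditions that leave the acetal and the retro-aldol-prone beta-hydroxy ketone undisturbed.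

Step 11
Reactants: 15 [(1S,6R)-6-[(tert-butyldimethylsilyloxy)methyl]-1-(dimethoxymethyl)-5,5-dimethyl-2-oxocyclohexyl]methyl 3-(ethylsulfanyl)-3-oxopropanoate
Product: 17 spiro unsaturated lactone bearing the C8 ethylthiocarbonyl group (5R,10S), via keto aldehyde 16 (not isolated)
Conditions: In(OTf)3 (5 mol %), acetone/H2O (20:1), rt; then piperidinium acetate (10 mol %), 4 Å molecular sieves, CH2Cl2, rt
Reagents that add atoms: water, O (oxygen retained only in 16)
Why: Lewis-acid-catalysed acetal hydrolysis releases the C9 aldehyde without cleaving the silyl ether, and an amine-catalysed intramolecular Knoevenagel condensation of the acidic thiomalonate methylene with this aldehyde (much faster than with the hindered C1 ketone) closes the six-membered lactone and creates the C8=C9 double bond.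

Step 12
Reactants: 17 spiro unsaturated lactone bearing the C8 ethylthiocarbonyl group; 18 buta-1,3-diene
Product: 19 cis-fused cyclohexene lactone with quaternary C8 (stereocentres as in 30)
Conditions: buta-1,3-diene (excess), Et2AlCl (30 mol %), CH2Cl2, −78 → 0 °C, sealed vessel
Reagents that add atoms: none
Why: Et2AlCl chelated between the C7 lactone carbonyl and the C15 thioester carbonyl lowers the LUMO of the C8=C9 alkene, which then undergoes a concerted, asynchronous, normal-demand [4+2] cycloaddition with s-cis butadiene, bonding C9–C11 and C8–C14. The closest known reaction type is the Lewis-acid-promoted Diels–Alder reaction of 2-acyl and 2-alkoxycarbonyl cycloalkenones and unsaturated lactones with butadiene, which builds a quaternary ring-fusion carbon. Ring C (C8, C9, C11, C12, C13, C14) is closed by intermolecular [4+2] annulation, both sigma bonds forming suprafacially on each partner. C8 and C9 arise in the same event, so C15 and H9 must end cis, and their absolute sense is controlled by the spiro centre C10: the C5 branch with its CH2OTBS group and the neighbouring gem-dimethyl group covers one face of the lactone, so the diene should add from the face of the flat C1 carbonyl. The step needs this facial selectivity, which rests on the substrate bias just described, and chemoselectivity for the carbon dienophile over the O=C15–C8=C9 oxadiene mode, which the bidentate chelate should secure; regiochemistry does not arise with the symmetric diene, and the C12=C13 alkene is left where the ring D closure needs it.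

Step 13
Reactants: 19 cis-fused cyclohexene lactone with quaternary C8
Product: 20 C15 aldehyde (formyl group on C8)
Conditions: Et3SiH, Pd/C (10 wt %), acetone, rt
Reagents that add atoms: none
Why: Fukuyama reduction: oxidative addition of zerovalent palladium into the C–S bond, transmetalation with the silane and reductive elimination give the aldehyde without touching the ketone, the lactone or the ring C alkene.

Step 14
Reactants: 20 C15 aldehyde; 21 ethynylmagnesium bromide
Product: 22 C15 propargylic alcohol (mixture of C15 epimers)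
Conditions: HC≡CMgBr (1.2 equiv), THF, −78 °C; aq. NH4Cl
Reagents that add atoms: none
Why: Grignard addition to an aldehyde, which at −78 °C is far more electrophilic than the alpha-quaternary C1 ketone or the lactone; the C15 epimers are both carried on because C15 is oxidised in step 16.

Step 15
Reactants: 22 C15 propargylic alcohol
Product: 24 bicyclo[3.2.1]octane allylic alcohol with exocyclic C16=C17 methylene, via vinylstannane 23 (not isolated)
Conditions: Bu3SnH (slow addition), AIBN (cat.), benzene, 80 °C; then pyridinium p-toluenesulfonate, CH2Cl2, rt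
Reagents that add atoms: tributyltin hydride, CCCC[SnH](CCCC)CCCC (tin retained only in 23)
Why: Tin-hydride-mediated radical cyclisation of a 1,6-enyne: the stannyl radical adds to the terminal alkyne carbon C17, the C16 vinyl radical closes 5-exo-trig onto C13 and the C12 radical is reduced, the axial C15 tether on C8 fixing the configuration of C13; acid then protodestannylates the vinylstannane.

Step 16
Reactants: 24 bicyclo[3.2.1]octane allylic alcohol
Product: 25 C15 ketone with exocyclic C16=C17 methylene
Conditions: Dess–Martin periodinane, NaHCO3, CH2Cl2, rt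
Reagents that add atoms: none
Why: Dess–Martin oxidation of the secondary allylic alcohol (either C15 epimer) gives the alpha-methylene ketone under buffered, non-basic conditions.

Step 17
Reactants: 25 C15 ketone with exocyclic C16=C17 methylene
Product: 27 C16 tertiary alpha-ketol (C6–OTBS), via hydroperoxide 26 (not isolated)
Conditions: Mn(dpm)3 (20 mol %), PhSiH3, O2 (1 atm), iPrOH/CH2Cl2, 0 °C → rt; then P(OEt)3
Reagents that add atoms: dioxygen, O=O
Why: Mukaiyama-type hydration of an enone: hydrogen-atom transfer from a manganese hydride to the terminal C17 gives the tertiary alpha-keto radical at C16, which should capture O2 on the exo face of the bicyclo[3.2.1]octane (the side of the one-carbon bridge C14), and the phosphite reduces the hydroperoxide to the C16 alcohol with the configuration of the target.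

Step 18
Reactants: 27 C16 tertiary alpha-ketol
Product: 29 ring A enone carrying C16–OSiMe3 and C6–OTBS, via bis-silyl enol ether 28 (not isolated)
Conditions: Me3SiOTf, Et3N, CH2Cl2, 0 °C; then Pd(OAc)2 (1.1 equiv), MeCN, rt
Reagents that add atoms: trimethylsilyl trifluoromethanesulfonate, C[Si](C)(C)OS(=O)(=O)C(F)(F)F
Why: Soft enolisation can only occur toward C2 (C10, C8 and C16 are quaternary) and silylates the tertiary hydroxyl at the same time, and Saegusa–Ito oxidation of the silyl enol ether (palladium enolate, beta-hydride elimination from C3) installs the C2=C3 alkene, over-oxidation being impossible next to the quaternary C4.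

Step 19
Reactants: 29 ring A enone carrying C16–OSiMe3 and C6–OTBS
Product: 30 CNP0530135.1
Conditions: HF·pyridine, THF, 0 °C → rt
Reagents that add atoms: none
Why: Fluoride-mediated cleavage of the primary TBS ether and the tertiary trimethylsilyl ether under mildly acidic conditions that should spare the enone, the alpha-ketol and the lactone.

**Compound list**

1 | 4,4-dimethylcyclohex-2-en-1-one | CC1(C)CCC(=O)C=C1 | starting material
2 | 4,4-dimethylcyclohexa-2,5-dien-1-one | CC1(C)C=CC(=O)C=C1 | intermediate
3 | (E)-(2-phenylethenyl)boronic acid | OB(O)/C=C/c1ccccc1 | starting material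
4 | (5R)-4,4-dimethyl-5-[(E)-2-phenylethenyl]cyclohex-2-en-1-one | CC1(C)C=CC(=O)C[C@@H]1/C=C/c1ccccc1 | intermediate
5 | (1S)-2,2-dimethyl-5-oxocyclohex-3-ene-1-carbaldehyde (C6 aldehyde, not isolated) | CC1(C)C=CC(=O)C[C@@H]1C=O | intermediate
6 | (5S)-5-(hydroxymethyl)-4,4-dimethylcyclohex-2-en-1-one | CC1(C)C=CC(=O)C[C@@H]1CO | intermediate
7 | (5S)-5-[(tert-butyldimethylsilyloxy)methyl]-4,4-dimethylcyclohex-2-en-1-one | CC1(C)C=CC(=O)C[C@@H]1CO[Si](C)(C)C(C)(C)C | intermediate
8 | (5S,6R)-5-[(tert-butyldimethylsilyloxy)methyl]-6-(hydroxymethyl)-4,4-dimethylcyclohex-2-en-1-one (5,6-trans) | CC1(C)C=CC(=O)[C@@H](CO)[C@@H]1CO[Si](C)(C)C(C)(C)C | intermediate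
9 | (5S,6R)-6-[(benzyloxy)methyl]-5-[(tert-butyldimethylsilyloxy)methyl]-4,4-dimethylcyclohex-2-en-1-one | CC1(C)C=CC(=O)[C@@H](COCc2ccccc2)[C@@H]1CO[Si](C)(C)C(C)(C)C | intermediate
10 | trimethylsilyl dienol ether of 9 (C1–OSiMe3, C1=C10 and C2=C3; not isolated) | CC1(C)C=CC(O[Si](C)(C)C)=C(COCc2ccccc2)[C@@H]1CO[Si](C)(C)C(C)(C)C | intermediate
11 | (5R,6S)-6-[(benzyloxy)methyl]-5-[(tert-butyldimethylsilyloxy)methyl]-6-(dimethoxymethyl)-4,4-dimethylcyclohex-2-en-1-one (C9 acetal trans, C20 cis to C6) | CC1(C)C=CC(=O)[C@](C(OC)OC)(COCc2ccccc2)[C@@H]1CO[Si](C)(C)C(C)(C)C | intermediate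
12 | (2S,3R)-3-[(tert-butyldimethylsilyloxy)methyl]-2-(dimethoxymethyl)-2-(hydroxymethyl)-4,4-dimethylcyclohexan-1-one | CC1(C)CCC(=O)[C@](C(OC)OC)(CO)[C@@H]1CO[Si](C)(C)C(C)(C)C | intermediate
13 | Meldrum's acid (2,2-dimethyl-1,3-dioxane-4,6-dione) | CC1(C)OC(=O)CC(=O)O1 | starting material
14 | 3-(ethylsulfanyl)-3-oxopropanoic acid | CCSC(=O)CC(=O)O | intermediate
15 | [(1S,6R)-6-[(tert-butyldimethylsilyloxy)methyl]-1-(dimethoxymethyl)-5,5-dimethyl-2-oxocyclohexyl]methyl 3-(ethylsulfanyl)-3-oxopropanoate | CC1(C)CCC(=O)[C@](C(OC)OC)(COC(=O)CC(=O)SCC)[C@@H]1CO[Si](C)(C)C(C)(C)C | intermediate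
16 | [(1S,6R)-6-[(tert-butyldimethylsilyloxy)methyl]-1-formyl-5,5-dimethyl-2-oxocyclohexyl]methyl 3-(ethylsulfanyl)-3-oxopropanoate (not isolated) | CC1(C)CCC(=O)[C@](C=O)(COC(=O)CC(=O)SCC)[C@@H]1CO[Si](C)(C)C(C)(C)C | intermediate
17 | spiro unsaturated lactone (5R,10S): ring A C1 ketone spiro-fused at C10 to the lactone C10–C20H2–O–C7(=O)–C8(COSEt)=C9H, CH2OTBS on C5 cis to C20 | CC1(C)CCC(=O)[C@]2(COC(=O)C(C(=O)SCC)=C2)[C@@H]1CO[Si](C)(C)C(C)(C)C | intermediate
18 | buta-1,3-diene | C=CC=C | starting material
19 | Diels–Alder adduct: cis-fused cyclohexene (C12=C13) lactone, quaternary C8 bearing COSEt cis to H9, stereocentres as in 30 | CC1(C)CCC(=O)[C@]2(COC(=O)[C@@]3(C(=O)SCC)CC=CC[C@H]32)[C@@H]1CO[Si](C)(C)C(C)(C)C | intermediate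
20 | C15 aldehyde (formyl on C8 in place of the thioester) | CC1(C)CCC(=O)[C@]2(COC(=O)[C@@]3(C=O)CC=CC[C@H]32)[C@@H]1CO[Si](C)(C)C(C)(C)C | intermediate
21 | ethynylmagnesium bromide | C#C[Mg]Br | starting material
22 | C15 propargylic alcohol (1-hydroxyprop-2-ynyl on C8, both C15 epimers) | CC1(C)CCC(=O)[C@]2(COC(=O)[C@@]3(C(O)C#C)CC=CC[C@H]32)[C@@H]1CO[Si](C)(C)C(C)(C)C | intermediate
23 | cyclised vinylstannane (C16=C17H–SnBu3, ring D closed; not isolated) | CC1(C)CCC(=O)[C@]2(COC(=O)[C@@]34C[C@@H](CC[C@H]32)C(=C[Sn](CCCC)(CCCC)CCCC)C4O)[C@@H]1CO[Si](C)(C)C(C)(C)C | intermediate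
24 | bicyclo[3.2.1]octane allylic alcohol (C15–OH, exocyclic C16=C17H2) | CC1(C)CCC(=O)[C@]2(COC(=O)[C@@]34C[C@@H](CC[C@H]32)C(=C)C4O)[C@@H]1CO[Si](C)(C)C(C)(C)C | intermediate
25 | C15 ketone with exocyclic C16=C17 methylene | CC1(C)CCC(=O)[C@]2(COC(=O)[C@@]34C[C@@H](CC[C@H]32)C(=C)C4=O)[C@@H]1CO[Si](C)(C)C(C)(C)C | intermediate
26 | C16 hydroperoxide (not isolated) | CC1(C)CCC(=O)[C@]2(COC(=O)[C@@]34C[C@@H](CC[C@H]32)[C@](C)(OO)C4=O)[C@@H]1CO[Si](C)(C)C(C)(C)C | intermediate
27 | C16 tertiary alpha-ketol (exo OH, C17 methyl), C6–OTBS | CC1(C)CCC(=O)[C@]2(COC(=O)[C@@]34C[C@@H](CC[C@H]32)[C@](C)(O)C4=O)[C@@H]1CO[Si](C)(C)C(C)(C)C | intermediate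
28 | C1=C2 trimethylsilyl enol ether with C16–OSiMe3 (not isolated) | CC1(C)CC=C(O[Si](C)(C)C)[C@]2(COC(=O)[C@@]34C[C@@H](CC[C@H]32)[C@](C)(O[Si](C)(C)C)C4=O)[C@@H]1CO[Si](C)(C)C(C)(C)C | intermediate
29 | ring A enone (C2=C3) with C16–OSiMe3 and C6–OTBS | CC1(C)C=CC(=O)[C@]2(COC(=O)[C@@]34C[C@@H](CC[C@H]32)[C@](C)(O[Si](C)(C)C)C4=O)[C@@H]1CO[Si](C)(C)C(C)(C)C | intermediate
30 | CNP0530135.1 (5R,8S,9S,10S,13R,16S in ent-kaurane numbering) | CC1(C)C=CC(=O)[C@]2(COC(=O)[C@@]34C[C@@H](CC[C@H]32)[C@](C)(O)C4=O)[C@@H]1CO | target

**Step count and risks**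

Total steps: 19. Longest linear sequence: 18 (steps 1–8 and 10–19; step 9 is a one-step side branch).

Most likely to fail:

1. Step 12. The cycloaddition at C9, which is flanked by the quaternary spiro carbon, may be slow. Lewis-acid-induced loss of the silyl ether or the hetero-Diels–Alder mode of the O=C15–C8=C9 oxadiene could then compete, and attack from the C5 face could erode the facial selectivity. Fallback: catalyst control replaces substrate control. Setting out again from 17, butadiene is added in the presence of a C2-symmetric Cu(OTf)2/tert-butyl-bis(oxazoline) complex, which binds the C7/C15 dicarbonyl unit in a bidentate manner. The ligand antipode is chosen to be matched with attack on the C1 face, and the reaction returns to the route at 19. No new compound is formed on the way (F0).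

2. Step 7. Enolisation next to the benzyloxymethyl group may end in beta-elimination of benzyl oxide, and bond formation at the fully substituted, doubly flanked C10 may be slow or poorly face-selective. Fallback: the C–C bond is made by delivery from oxygen. Setting out from 9, the lithium enolate (LiN(SiMe3)2, THF, −78 °C) is O-acylated with allyl chloroformate to give the allyl dienyl carbonate F1. A Tsuji decarboxylative allylation (Pd2(dba)3, PPh3, THF) should then transfer the allyl group to C10 on the face opposite C6, giving the C10-allyl ketone F2. Isomerisation with RuHCl(CO)(PPh3)3 in toluene at 80 °C gives the prop-1-enyl ketone F3. OsO4/NaIO4 cleavage of this electron-richer alkene gives the alpha-formyl ketone F4, and acetalisation (HC(OMe)3, pyridinium p-toluenesulfonate, MeOH) returns to the route at 11.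

3. Step 2. Insertion at the neopentyl beta-carbon of the dienone may be slow, so protodeboronation of the alkenylboronic acid or a second addition to the product enone could intervene, and the level and sense of enantioselection on this substrate are untested. Fallback: iminium organocatalysis with a one-carbon nucleophile. Setting out from 2, nitromethane is added under catalysis by 9-amino-9-deoxy-epi-quinine or 9-amino-9-deoxy-epi-quinidine (whichever pseudo-enantiomer gives the required C5 configuration) with benzoic acid, giving the nitromethyl enone F5. A buffered Nef reaction (NaOMe, MeOH; then aqueous TiCl3, NH4OAc) converts it into aldehyde 5, where the sequence rejoins the route in the borohydride stage of step 3.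

**Further compounds**

F0 | step 12 | none | none
F1 | step 7 | allyl carbonate of the C1 dienol of 9 (C1=C10, C2=C3) | CC1(C)C=CC(OC(=O)OCC=C)=C(COCc2ccccc2)[C@@H]1CO[Si](C)(C)C(C)(C)C
F2 | step 7 | (5R,6S)-6-allyl-6-[(benzyloxy)methyl]-5-[(tert-butyldimethylsilyloxy)methyl]-4,4-dimethylcyclohex-2-en-1-one | CC1(C)C=CC(=O)[C@](CC=C)(COCc2ccccc2)[C@@H]1CO[Si](C)(C)C(C)(C)C
F3 | step 7 | C10 (E)-prop-1-enyl analogue of F2 (configured as 11) | CC1(C)C=CC(=O)[C@](/C=C/C)(COCc2ccccc2)[C@@H]1CO[Si](C)(C)C(C)(C)C
F4 | step 7 | C10 formyl ketone (free C9 aldehyde corresponding to 11) | CC1(C)C=CC(=O)[C@](C=O)(COCc2ccccc2)[C@@H]1CO[Si](C)(C)C(C)(C)C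
F5 | step 2 | (5S)-4,4-dimethyl-5-(nitromethyl)cyclohex-2-en-1-one | CC1(C)C=CC(=O)C[C@@H]1C[N+](=O)[O-]
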